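**Retrosynthetic overview**
1. The target is reached from its 4-hydroxy derivative by thioacylation and Barton–McCombie reduction; this temporary oxygen at C4 is the price of the union below.
2. Key disconnection: the bonds C4–C4a and O1–C7a, made in one flask by a vinylogous Mukaiyama aldol / hydroperoxide-Michael annulation of an α-silylperoxy aldehyde with 2-methyl-5-(trimethylsilyloxy)furan.
3. Enabling feature: C4a and C7a are the γ- and β-carbons of the butenolide hidden in the lactone ring (O5–C6–C7–C7a–C4a). C4a is therefore nucleophilic as the silyloxyfuran terminus and C7a becomes the Michael terminus, while C4–C3–O2–O1 is a 1,4 carbon-electrophile/oxygen-nucleophile unit (aldehyde carbon, hydroperoxide oxygen).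
4. The peroxy aldehyde comes from a methyl ketone by catalytic asymmetric Corey–Chaykovsky epoxidation and invertive perhydrolysis (sets C3); the ketone comes from (R)-citronellal (sets C2′) by ozonolysis and Julia–Kocienski olefination.
5. Ring order: the lactone ring arrives preformed as the furan; the 1,2-dioxane ring closes in the key step.

Key step: step 12

Remark on numbering: ring atoms are numbered as in furo[3,2-c][1,2]dioxine (O1, O2, C3, C4, C4a, O5, C6, C7, C7a); the side chain on C3 carries primed numbers.
Assumption: the carbinol centre at C4 created in step 12 is removed in step 14, so its configuration is left open in names and SMILES (likewise C2 of alcohol 6, removed in step 4).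

**Step 1**
Reactants: 1 (E)-5-phenylpent-4-en-1-ol; 2 1-phenyl-1H-tetrazole-5-thiol
Product: 3 1-phenyl-5-{[(4E)-5-phenylpent-4-en-1-yl]sulfanyl}-1H-tetrazole
Conditions: PPh3, DIAD, THF, 0 °C → rt
Reagents that add atoms: none
Why: Mitsunobu thioetherification, in which the acidic tetrazole thiol displaces the activated primary alcohol in an SN2 step and no stereocentre is involved.

**Step 2**
Reactants: 3 sulfide
Product: 4 1-phenyl-5-{[(4E)-5-phenylpent-4-en-1-yl]sulfonyl}-1H-tetrazole
Conditions: (NH4)6Mo7O24·4H2O (cat.), 30% H2O2, EtOH, 0 °C → rt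
Reagents that add atoms: hydrogen peroxide, OO
Why: Molybdate-catalysed peroxide oxidation takes the sulfide to the sulfone much faster than it epoxidises the conjugated alkene, so the E-styrene should survive.

**Step 3**
Reactants: 5 (R)-citronellal
Product: 6 (4R)-4,8-dimethylnon-7-en-2-ol (both C2 epimers)
Conditions: MeMgBr, Et2O, −78 → 0 °C; aq. NH4Cl
Reagents that add atoms: methylmagnesium bromide, C[Mg]Br
Why: Grignard 1,2-addition to the aldehyde, whose new carbinol centre is erased in step 4, while the methyl-bearing centre is not α to the carbonyl and cannot epimerise.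

**Step 4**
Reactants: 6 alcohol
Product: 7 (4R)-4,8-dimethylnon-7-en-2-one
Conditions: Dess–Martin periodinane, CH2Cl2, rt
Reagents that add atoms: none
Why: Dess–Martin oxidation of the secondary alcohol to the methyl ketone under neutral conditions that leave the trisubstituted alkene and the β-stereocentre alone.

**Step 5**
Reactants: 7 enone precursor (alkenyl ketone)
Product: 9 (4R)-4-methyl-6-oxoheptanal, via ozonide 8 (not isolated)
Conditions: O3, CH2Cl2, −78 °C; then Me2S, −78 °C → rt
Reagents that add atoms: ozone, [O-][O+]=O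
Why: Ozonolysis cleaves the only C=C bond through the secondary ozonide, which dimethyl sulfide reduces to the aldehyde, and the ketone is inert.

**Step 6**
Reactants: 4 sulfone; 9 keto aldehyde
Product: 10 (4R,7E,11E)-4-methyl-12-phenyldodeca-7,11-dien-2-one
Conditions: 4, KN(SiMe3)2, DME, −78 °C; then 9, −78 °C → rt
Reagents that add atoms: none
Why: Julia–Kocienski olefination, in which the pre-formed potassium sulfonyl carbanion adds to the aldehyde far faster than to the methyl ketone and Smiles rearrangement/elimination in DME should give the E-alkene.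

**Step 7**
Reactants: 10 dienyl methyl ketone
Product: 11 (2S)-2-methyl-2-[(2R,5E,9E)-2-methyl-10-phenyldeca-5,9-dien-1-yl]oxirane
Conditions: Me3S(O)I, NaH, THF, rt (ylide); then 10, LaLi3(binaphtholate)3 (5 mol%, enantiomer selected for Re-face attack), tris(2,4,6-trimethoxyphenyl)phosphine oxide (5 mol%), 5 Å sieves, THF, rt
Reagents that add atoms: trimethylsulfoxonium iodide, C[S+](C)(C)=O.[I-]
Why: Catalytic asymmetric Corey–Chaykovsky epoxidation of a methyl ketone, in which the lanthanum–lithium binaphtholate binds ketone and ylide and delivers CH2 to the Re face under catalyst control, setting the oxirane carbon as S.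

**Step 8**
Reactants: 11 epoxide
Product: 12 (2R,4R,7E,11E)-2-hydroperoxy-2,4-dimethyl-12-phenyldodeca-7,11-dien-1-ol
Conditions: anhydrous H2O2 in Et2O, H3PMo12O40 (cat.), rt
Reagents that add atoms: hydrogen peroxide, OO
Why: Acid-type perhydrolysis of a 2,2-disubstituted oxirane, in which H2O2 opens the activated epoxide at the tertiary carbon in a borderline SN2 step with inversion, turning the S oxirane carbon into the R tertiary hydroperoxide (future C3).

**Step 9**
Reactants: 12 hydroperoxy alcohol
Product: 13 (2R,4R,7E,11E)-2,4-dimethyl-12-phenyl-2-[(triethylsilyl)peroxy]dodeca-7,11-dien-1-ol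
Conditions: Et3SiCl (1.05 equiv), imidazole, CH2Cl2, −40 °C
Reagents that add atoms: chlorotriethylsilane, CC[Si](Cl)(CC)CC
Why: Chemoselective O-silylation, since the hydroperoxide O–H is more acidic and (α-effect) more nucleophilic than the neopentylic primary alcohol, so one equivalent of silyl chloride should cap the peroxide only.

**Step 10**
Reactants: 13 silylperoxy alcohol
Product: 14 (2R,4R,7E,11E)-2,4-dimethyl-12-phenyl-2-[(triethylsilyl)peroxy]dodeca-7,11-dienal
Conditions: Dess–Martin periodinane, pyridine, CH2Cl2, 0 °C
Reagents that add atoms: none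
Why: Dess–Martin oxidation of the primary alcohol to a non-enolisable α-quaternary aldehyde, with the silyl peroxide, the alkenes and both stereocentres inert to the periodinane.

**Step 11**
Reactants: 15 α-angelica lactone (5-methylfuran-2(3H)-one)
Product: 16 trimethyl[(5-methylfuran-2-yl)oxy]silane
Conditions: Me3SiCl, Et3N, Et2O, 0 °C → rt; distillation
Reagents that add atoms: chlorotrimethylsilane, C[Si](C)(C)Cl
Why: Soft enolisation and O-silylation of the deconjugated butenolide gives the aromatic 2-silyloxyfuran, the silyl dienolate needed as γ-nucleophile.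

**Step 12**
Reactants: 14 silylperoxy aldehyde; 16 silyloxyfuran
Product: 19 (3R,4aS,7aS)-4-hydroxy-3,4a-dimethyl-3-[(2R,5E,9E)-2-methyl-10-phenyldeca-5,9-dien-1-yl]tetrahydro-3H-furo[3,2-c][1,2]dioxin-6(4H)-one, via aldol silyl ether 17 (not isolated), via hydroperoxy butenolide 18 (not isolated)
Conditions: Ti(OiPr)4 + BINOL (1:1, 20 mol%; BINOL enantiomer selected for the 5R butenolide), Et2O, −20 °C; then Bu4NF, AcOH, THF, 0 °C; then Et2NH (cat.), CF3CH2OH, 0 °C → rt
Reagents that add atoms: none
Why: Proposed new method: the titanium–BINOL Lewis acid activates the non-enolisable α-silylperoxy aldehyde, the γ-carbon of silyl dienolate 16 attacks the carbonyl through an open vinylogous Mukaiyama aldol transition state with silyl transfer to the aldolate (C4–C4a bond, giving 17), buffered fluoride then frees the hydroperoxide (18) and the amine triggers its conjugate addition to the butenolide β-carbon (O1–C7a bond). The closest known reaction types are the catalytic asymmetric vinylogous Mukaiyama aldol of 2-silyloxyfurans with α-oxygenated aldehydes and the base-mediated intramolecular hydroperoxide Michael addition to butenolides; they have not been run in sequence on a peroxide-bearing aldehyde. No ring closes in the aldol event (the lactone ring arrives as the furan), and the 1,2-dioxane ring closes by 6-exo-trig attack of the hydroperoxide oxygen. C4a is set by the catalyst, which shields one aldehyde face while the open transition state couples the furan face to it; C7a follows from the tether, because the peroxide can reach the β-carbon only on the face of the C4–C4a bond, which gives the cis ring fusion; the C4 carbinol centre is not needed and C3 is not touched. The step needs γ- rather than α-attack of the furan, secured by the silyl dienolate (Mukaiyama) mode, and survival of the O–O bond, secured by silyl capping of the hydroperoxide, the absence of any enolisable hydrogen at the α-quaternary aldehyde and the mild alkoxide Lewis acid at low temperature.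

**Step 13**
Reactants: 19 bicyclic alcohol
Product: 20 O-phenyl thionocarbonate of 19 (O-phenyl carbonothioate at the C4 oxygen)
Conditions: PhOC(S)Cl, pyridine, DMAP (cat.), CH2Cl2, 0 °C → rt
Reagents that add atoms: O-phenyl chlorothionoformate, S=C(Cl)Oc1ccccc1
Why: O-acylation of the secondary alcohol with the aryl chlorothionoformate under weakly basic conditions, which should not open the β-peroxy lactone, gives the radical precursor for the Barton–McCombie reaction.

**Step 14**
Reactants: 20 thionocarbonate
Product: 21 (3R,4aS,7aS)-3,4a-dimethyl-3-[(2R,5E,9E)-2-methyl-10-phenyldeca-5,9-dien-1-yl]tetrahydro-3H-furo[3,2-c][1,2]dioxin-6(4H)-one (target)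
Conditions: (Me3Si)3SiH, AIBN (cat.), toluene, 80 °C
Reagents that add atoms: none
Why: Barton–McCombie deoxygenation, in which the silyl radical adds to C=S, β-scission gives the ring C4 radical and this takes hydrogen from the silane; the endocyclic radical cannot align with the O–O bond for homolytic substitution, so the peroxide should survive, the carbinol centre is erased and C3, C4a and C7a are unchanged.

**Compound list**
1 | (E)-5-phenylpent-4-en-1-ol | OCCC/C=C/c1ccccc1 | starting material
2 | 1-phenyl-1H-tetrazole-5-thiol | Sc1nnnn1-c1ccccc1 | starting material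
3 | 1-phenyl-5-{[(4E)-5-phenylpent-4-en-1-yl]sulfanyl}-1H-tetrazole | C(CC/C=C/c1ccccc1)Sc1nnnn1-c1ccccc1 | intermediate
4 | 1-phenyl-5-{[(4E)-5-phenylpent-4-en-1-yl]sulfonyl}-1H-tetrazole | O=S(=O)(CCC/C=C/c1ccccc1)c1nnnn1-c1ccccc1 | intermediate
5 | (R)-citronellal, (3R)-3,7-dimethyloct-6-enal | C[C@H](CCC=C(C)C)CC=O | starting material
6 | (4R)-4,8-dimethylnon-7-en-2-ol, C2 epimers | C[C@H](CCC=C(C)C)CC(C)O | intermediate
7 | (4R)-4,8-dimethylnon-7-en-2-one | C[C@H](CCC=C(C)C)CC(C)=O | intermediate
8 | ozonide, 3,3-dimethyl-5-[(3R)-3-methyl-5-oxohexyl]-1,2,4-trioxolane | C[C@H](CCC1OOC(C)(C)O1)CC(C)=O | intermediate (not isolated)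
9 | (4R)-4-methyl-6-oxoheptanal | C[C@H](CCC=O)CC(C)=O | intermediate
10 | (4R,7E,11E)-4-methyl-12-phenyldodeca-7,11-dien-2-one | C[C@H](CC/C=C/CC/C=C/c1ccccc1)CC(C)=O | intermediate
11 | (2S)-2-methyl-2-[(2R,5E,9E)-2-methyl-10-phenyldeca-5,9-dien-1-yl]oxirane | C[C@H](CC/C=C/CC/C=C/c1ccccc1)C[C@@]1(C)CO1 | intermediate
12 | (2R,4R,7E,11E)-2-hydroperoxy-2,4-dimethyl-12-phenyldodeca-7,11-dien-1-ol | C[C@H](CC/C=C/CC/C=C/c1ccccc1)C[C@](C)(CO)OO | intermediate
13 | (2R,4R,7E,11E)-2,4-dimethyl-12-phenyl-2-[(triethylsilyl)peroxy]dodeca-7,11-dien-1-ol | C[C@H](CC/C=C/CC/C=C/c1ccccc1)C[C@](C)(CO)OO[Si](CC)(CC)CC | intermediate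
14 | (2R,4R,7E,11E)-2,4-dimethyl-12-phenyl-2-[(triethylsilyl)peroxy]dodeca-7,11-dienal | C[C@H](CC/C=C/CC/C=C/c1ccccc1)C[C@](C)(C=O)OO[Si](CC)(CC)CC | intermediate
15 | α-angelica lactone, 5-methylfuran-2(3H)-one | CC1=CCC(=O)O1 | starting material
16 | trimethyl[(5-methylfuran-2-yl)oxy]silane | Cc1ccc(O[Si](C)(C)C)o1 | intermediate
17 | aldol silyl ether, (5R)-5-methyl-5-[(2R,4R,7E,11E)-2,4-dimethyl-12-phenyl-2-(triethylsilylperoxy)-1-(trimethylsilyloxy)dodeca-7,11-dien-1-yl]furan-2(5H)-one, C1 of the chain open | C[C@H](CC/C=C/CC/C=C/c1ccccc1)C[C@](C)(C(O[Si](C)(C)C)[C@]1(C)OC(=O)C=C1)OO[Si](CC)(CC)CC | intermediate (not isolated)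
18 | hydroperoxy butenolide, (5R)-5-[(2R,4R,7E,11E)-2-hydroperoxy-1-hydroxy-2,4-dimethyl-12-phenyldodeca-7,11-dien-1-yl]-5-methylfuran-2(5H)-one, C1 of the chain open | C[C@H](CC/C=C/CC/C=C/c1ccccc1)C[C@](C)(C(O)[C@]1(C)OC(=O)C=C1)OO | intermediate (not isolated)
19 | (3R,4aS,7aS)-4-hydroxy-3,4a-dimethyl-3-[(2R,5E,9E)-2-methyl-10-phenyldeca-5,9-dien-1-yl]tetrahydro-3H-furo[3,2-c][1,2]dioxin-6(4H)-one, C4 open | C[C@H](CC/C=C/CC/C=C/c1ccccc1)C[C@]1(C)C(O)[C@]2(C)OC(=O)C[C@@H]2OO1 | intermediate
20 | O-phenyl thionocarbonate of 19 at the C4 oxygen, C4 open | C[C@H](CC/C=C/CC/C=C/c1ccccc1)C[C@]1(C)C(OC(=S)Oc3ccccc3)[C@]2(C)OC(=O)C[C@@H]2OO1 | intermediate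
21 | (3R,4aS,7aS)-3,4a-dimethyl-3-[(2R,5E,9E)-2-methyl-10-phenyldeca-5,9-dien-1-yl]tetrahydro-3H-furo[3,2-c][1,2]dioxin-6(4H)-one | C[C@H](CC/C=C/CC/C=C/c1ccccc1)C[C@]1(C)C[C@]2(C)OC(=O)C[C@@H]2OO1 | target

**Totals**
Total step count: 14. Longest linear sequence: 11 steps (3, 4, 5, 6, 7, 8, 9, 10, 12, 13, 14).

**Steps most likely to fail**

Step 12 (Proposed new method). What may go wrong: Lewis-acid-induced heterolysis and rearrangement of the silyl peroxide before the aldol event, or weak facial control at the congested γ-carbon. The fallback uses known chemistry and reverses the polarity of the union, so that no peroxide is present when the carbon–carbon bond forms. It sets out from dienyl ketone 10. Kinetic enolisation and silylation (LiN(iPr)2, Me3SiCl, THF, −78 °C) gives the trimethylsilyl enol ether F1. Me3SiOSO2CF3-mediated Mukaiyama-type substitution of 5-methoxy-5-methylfuran-2(5H)-one by F1 gives the keto butenolide F2, with the C4–C4a bond in place and C4 as CH2. MeTi(OiPr)3 adds to the ketone only and gives the tertiary alcohol F3. 50% H2O2 with catalytic H2SO4 converts it through the tertiary cation into the tertiary hydroperoxide F4. Et2NH in CF3CH2OH then closes the dioxane by peroxide Michael addition, and the fallback comes back to the route at target 21. C3 and C4a are not controlled in this sequence, so 21 would have to be separated from its ring diastereomers by preparative HPLC.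

Step 14. What may go wrong: attack of the silyl radical on the O–O bond outruns the chain, or the doubly neopentylic radical precursor is not formed cleanly in step 13, so that the temporary oxygen at C4 cannot be removed. The fallback changes the union so that C4 never carries oxygen. It sets out from dienyl ketone 10. Kinetic enolate formation and bromination (LiN(iPr)2, then NBS, THF, −78 °C) gives the bromomethyl ketone F5. AgOCOCF3-promoted γ-alkylation of silyloxyfuran 16 with F5 (CH2Cl2, −78 °C → rt) gives the keto butenolide F2, which is taken on through the tertiary alcohol F3 and the tertiary hydroperoxide F4 as above. The fallback comes back to the route at target 21, again with chromatographic separation of the ring diastereomers.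

Step 9. What may go wrong: competing silylation of the primary alcohol, or silyl migration from the peroxide to the alcohol. The fallback sets out from hydroperoxy alcohol 12. Exhaustive silylation (Et3SiOSO2CF3, 2,6-lutidine, CH2Cl2, −78 °C) gives the bis(triethylsilyl) derivative F6. Swern oxidation ((COCl)2, DMSO, Et3N, CH2Cl2, −78 → −20 °C), which cleaves and oxidises primary triethylsilyl ethers directly, converts F6 into the aldehyde. The fallback comes back to the route at aldehyde 14 and skips step 10.

**Further compounds**
F1 | step 12 | trimethyl{[(4R,7E,11E)-4-methyl-12-phenyldodeca-1,7,11-trien-2-yl]oxy}silane | C=C(O[Si](C)(C)C)C[C@H](C)CC/C=C/CC/C=C/c1ccccc1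
F2 | step 12 | 5-methyl-5-[(4R,7E,11E)-4-methyl-2-oxo-12-phenyldodeca-7,11-dien-1-yl]furan-2(5H)-one, C5 epimers | CC1(CC(=O)C[C@H](C)CC/C=C/CC/C=C/c2ccccc2)OC(=O)C=C1
F3 | step 12 | 5-[(4R,7E,11E)-2-hydroxy-2,4-dimethyl-12-phenyldodeca-7,11-dien-1-yl]-5-methylfuran-2(5H)-one, epimers at C5 and the carbinol carbon | CC1(CC(C)(O)C[C@H](C)CC/C=C/CC/C=C/c2ccccc2)OC(=O)C=C1
F4 | step 12 | 5-[(4R,7E,11E)-2-hydroperoxy-2,4-dimethyl-12-phenyldodeca-7,11-dien-1-yl]-5-methylfuran-2(5H)-one, epimers at C5 and the peroxide carbon | CC1(CC(C)(OO)C[C@H](C)CC/C=C/CC/C=C/c2ccccc2)OC(=O)C=C1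
F5 | step 14 | (4R,7E,11E)-1-bromo-4-methyl-12-phenyldodeca-7,11-dien-2-one | BrCC(=O)C[C@H](C)CC/C=C/CC/C=C/c1ccccc1
F6 | step 9 | triethyl{[(2R,4R,7E,11E)-2,4-dimethyl-12-phenyl-2-(triethylsilylperoxy)dodeca-7,11-dien-1-yl]oxy}silane | C[C@H](CC/C=C/CC/C=C/c1ccccc1)C[C@](C)(CO[Si](CC)(CC)CC)OO[Si](CC)(CC)CC
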